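**Plan**

- Rings: A = the 4-hydroxy-3-aryloxyphenyl ring, B = the para-phenylene ring, C = the 3,4-dioxygenated ring, D = the meta-phenylene ring.
- Retrosynthesis cuts, in order: the two methyl ethers on ring C; ring A back to a 2-aryloxycyclohex-2-enone (de-aromatization); the macrocycle at the ether bond between the ring B oxygen and the ring A carbon, giving a ring B phenol and a 2,3-epoxycyclohexanone; ring A itself into a 4-arylbutanal and methyl vinyl ketone; then the B–C ethano bridge (Wittig), the C–D ether (Ullmann) and the ring D–chain bond (Sonogashira).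
- Feature that makes the ring closure possible: in ring A the ether carbon is the ring neighbour of the hydroxyl carbon, and the ethano chain is para to that hydroxyl. This is the C2/C1/C4 pattern of a 4-substituted cyclohexanone, in which the C1 ketone activates C2 for SN2 attack and later becomes the free phenol OH without a protecting group.
- Forward order: ring D chain, C–D ether, B–C stilbene, global hydrogenation, ring A built as a cyclohexenone, epoxide, 18-membered ring closure, aromatization, demethylation.
- Stereochemistry: the target has no stereocentre; the sp3 centres of the ring A precursors are racemic and are erased by dehydration and aromatization.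

Key step: step 10

Remark: compound 10 is an E/Z mixture and compounds 15–21 are racemic (17 and 19 as diastereomer mixtures). All of these elements disappear later, so the SMILES carry no stereodescriptors.

**Route**

Step 1
Reactants: 1 3-iodophenol; 2 4,4-diethoxybut-1-yne
Product: 3 3-(4,4-diethoxybut-1-yn-1-yl)phenol
Conditions: PdCl2(PPh3)2 (cat.), CuI (cat.), Et3N, THF, rt
Reagents that add atoms: none
Why: Sonogashira coupling of an aryl iodide with a terminal alkyne tolerates the free phenol and the acetal and installs the four-carbon chain of the later annulation.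

Step 2
Reactants: 3 3-(4,4-diethoxybut-1-yn-1-yl)phenol; 4 2-bromo-3,4-dimethoxybenzaldehyde
Product: 5 2-[3-(4,4-diethoxybut-1-yn-1-yl)phenoxy]-3,4-dimethoxybenzaldehyde
Conditions: CuI (cat.), N,N-dimethylglycine hydrochloride (cat.), Cs2CO3, 1,4-dioxane, 90 °C
Reagents that add atoms: none
Why: Ullmann diaryl ether coupling should be helped by the ortho formyl group of the bromide, while the internal alkyne, the acetal and the non-enolizable aldehyde are inert to carbonate base.

Step 3
Reactants: 6 1-(benzyloxy)-4-(chloromethyl)benzene; 7 triphenylphosphine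
Product: 8 [4-(benzyloxy)benzyl]triphenylphosphonium chloride
Conditions: PhMe, reflux
Reagents that add atoms: none
Why: SN2 quaternization of a benzylic chloride by PPh3 gives the salt, which should precipitate from toluene.

Step 4
Reactants: 5 2-[3-(4,4-diethoxybut-1-yn-1-yl)phenoxy]-3,4-dimethoxybenzaldehyde; 8 [4-(benzyloxy)benzyl]triphenylphosphonium chloride
Product: 10 1-{2-[4-(benzyloxy)phenyl]ethenyl}-2-[3-(4,4-diethoxybut-1-yn-1-yl)phenoxy]-3,4-dimethoxybenzene (E/Z mixture), via ylide 9 (not isolated)
Conditions: K2CO3, 18-crown-6 (cat.), CH2Cl2, reflux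
Reagents that add atoms: none
Why: Wittig olefination of an aromatic aldehyde with a semi-stabilized benzyl ylide under mild carbonate conditions joins rings B and C, and the alkene geometry is irrelevant because the double bond is hydrogenated next.

Step 5
Reactants: 10 1-{2-[4-(benzyloxy)phenyl]ethenyl}-2-[3-(4,4-diethoxybut-1-yn-1-yl)phenoxy]-3,4-dimethoxybenzene
Product: 11 4-(2-{2-[3-(4,4-diethoxybutyl)phenoxy]-3,4-dimethoxyphenyl}ethyl)phenol
Conditions: H2 (1 atm), 10% Pd/C, EtOAc–EtOH, rt
Reagents that add atoms: none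
Why: One catalytic hydrogenation should saturate the stilbene and the alkyne and cleave the benzyl ether by hydrogenolysis, leaving the diaryl ether, the methyl ethers and the acetal untouched under neutral conditions.

Step 6
Reactants: 11 4-(2-{2-[3-(4,4-diethoxybutyl)phenoxy]-3,4-dimethoxyphenyl}ethyl)phenol
Product: 12 {4-[2-(2-[3-(4,4-diethoxybutyl)phenoxy]-3,4-dimethoxyphenyl)ethyl]phenoxy}triisopropylsilane
Conditions: TIPSCl, imidazole, DMF, rt
Reagents that add atoms: triisopropylsilyl chloride, CC(C)[Si](Cl)(C(C)C)C(C)C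
Why: Silylation of the only free hydroxyl masks the ring B phenol as an acid- and base-tolerant ether that fluoride can remove at the moment of ring closure.

Step 7
Reactants: 12 {4-[2-(2-[3-(4,4-diethoxybutyl)phenoxy]-3,4-dimethoxyphenyl)ethyl]phenoxy}triisopropylsilane
Product: 13 4-[3-(2,3-dimethoxy-6-{2-[4-(triisopropylsilyloxy)phenyl]ethyl}phenoxy)phenyl]butanal
Conditions: 1 M HCl, THF, rt
Reagents that add atoms: water, O
Why: Dilute aqueous acid hydrolyses the diethyl acetal to the aldehyde through the oxocarbenium ion, conditions under which aryl triisopropylsilyl ethers and aryl ethers are stable.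

Step 8
Reactants: 13 4-[3-(2,3-dimethoxy-6-{2-[4-(triisopropylsilyloxy)phenyl]ethyl}phenoxy)phenyl]butanal; 14 methyl vinyl ketone
Product: 16 4-{2-[3-(2,3-dimethoxy-6-{2-[4-(triisopropylsilyloxy)phenyl]ethyl}phenoxy)phenyl]ethyl}cyclohex-2-en-1-one (racemic), via keto aldehyde 15 (not isolated)
Conditions: Et2NSiMe3 (cat.), MeCN, 80 °C; then TsOH·H2O (cat.), PhMe, 80 °C
Reagents that add atoms: none
Why: Enamine-catalysed Michael addition of the aldehyde to the enone followed by acid-catalysed intramolecular aldol condensation (Robinson-type annulation, only the six-membered mode being possible) builds ring A as a 4-substituted cyclohex-2-enone whose racemic C4 centre is erased in step 11.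

Step 9
Reactants: 16 4-{2-[3-(2,3-dimethoxy-6-{2-[4-(triisopropylsilyloxy)phenyl]ethyl}phenoxy)phenyl]ethyl}cyclohex-2-en-1-one
Product: 17 5-{2-[3-(2,3-dimethoxy-6-{2-[4-(triisopropylsilyloxy)phenyl]ethyl}phenoxy)phenyl]ethyl}-7-oxabicyclo[4.1.0]heptan-2-one (diastereomer mixture, epoxide trans to the side chain expected to predominate)
Conditions: t-BuOOH (in decane), DBU, CH2Cl2, 0 °C to rt
Reagents that add atoms: tert-butyl hydroperoxide, CC(C)(C)OO
Why: Weitz–Scheffer nucleophilic epoxidation under anhydrous amine-base conditions converts the enone into the 2,3-epoxy ketone without touching the electron-rich arenes or the silyl ether, and the new stereocentres need no control because both are destroyed in step 10.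

Step 10
Reactants: 17 5-{2-[3-(2,3-dimethoxy-6-{2-[4-(triisopropylsilyloxy)phenyl]ethyl}phenoxy)phenyl]ethyl}-7-oxabicyclo[4.1.0]heptan-2-one
Product: 20 macrocyclic 2-aryloxycyclohex-2-en-1-one (the 18-membered ring of the target with ring A as a cyclohex-2-enone: C1 ketone, C2 bearing the ring B oxygen, C4 bearing the ethano link to ring D; ring C as its dimethyl ether; racemic), via cesium phenoxide 18 (not isolated), via aldol alkoxide 19 (not isolated)
Conditions: CsF, DMF, 60 °C, syringe-pump addition of 17 to high dilution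
Reagents that add atoms: none
Why: Fluoride removes the triisopropylsilyl group and releases cesium phenoxide 18 at low stationary concentration; its oxygen attacks C2 of the oxirane, the carbon alpha to the ketone, in an SN2 opening with inversion, and the resulting beta-alkoxy ketone 19 loses hydroxide from C3 by E1cB elimination to give the 2-aryloxy enone. The closest known reaction type is the base-mediated coupling of phenols with 2,3-epoxycyclohexanones to 2-aryloxycyclohex-2-enones, the epoxide counterpart of the Williamson reaction of alpha-halo ketones. The 18-membered ring closes in the 18-exo-tet mode, since the breaking C2–O bond of the oxirane lies outside the new ring. No lasting stereocentre is created: C2 and C3 become sp2 and the C4 centre stays racemic until aromatization, so every epoxide diastereomer converges on 20. The step needs alpha- over beta-opening, which the carbonyl secures by lowering the SN2 barrier at C2 while the C4 side chain shields C3, and it needs cyclization over oligomerization, which slow addition and in-situ unmasking of the nucleophile secure. Ring A is still a puckered cyclohexanone at this stage, so the ansa chain should reach C2 with less strain than a closure on a flat arene would impose.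

Step 11
Reactants: 20 macrocyclic 2-aryloxycyclohex-2-en-1-one
Product: 22 marchantin H ring C dimethyl ether (the target macrocycle with OMe in place of the two ring C hydroxyls and a free ring A phenol), via dienone 21 (not isolated)
Conditions: Pd(OCOCF3)2 (cat.), 2-(dimethylamino)pyridine (cat.), TsOH·H2O (cat.), O2 (1 atm), DMSO, 80 °C
Reagents that add atoms: none
Why: Aerobic dehydrogenation through a divalent palladium enolate at C6 and beta-hydride elimination from C5 should give the cyclohexa-2,5-dienone, which tautomerizes at once to the phenol, erasing the C4 stereocentre and revealing the ring A hydroxyl.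

Step 12
Reactants: 22 marchantin H ring C dimethyl ether
Product: 23 marchantin H
Conditions: BBr3, CH2Cl2, −78 °C to rt; then H2O
Reagents that add atoms: none
Why: Lewis acid cleavage of the two aryl methyl ethers by BBr3 (bromide attack on the O-methyl of the boron-complexed ether) leaves diaryl ethers intact and frees the ring C catechol.

**Compound list**

1 | 3-iodophenol | Oc1cccc(I)c1 | starting material
2 | 4,4-diethoxybut-1-yne | C#CCC(OCC)OCC | starting material
3 | 3-(4,4-diethoxybut-1-yn-1-yl)phenol | Oc1cccc(c1)C#CCC(OCC)OCC | intermediate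
4 | 2-bromo-3,4-dimethoxybenzaldehyde | O=Cc1ccc(OC)c(OC)c1Br | starting material
5 | 2-[3-(4,4-diethoxybut-1-yn-1-yl)phenoxy]-3,4-dimethoxybenzaldehyde | O=Cc1ccc(OC)c(OC)c1Oc1cccc(c1)C#CCC(OCC)OCC | intermediate
6 | 1-(benzyloxy)-4-(chloromethyl)benzene | ClCc1ccc(OCc2ccccc2)cc1 | starting material
7 | triphenylphosphine | c1ccc(cc1)P(c1ccccc1)c1ccccc1 | starting material
8 | [4-(benzyloxy)benzyl]triphenylphosphonium chloride | [Cl-].c1ccc(cc1)COc1ccc(cc1)C[P+](c1ccccc1)(c1ccccc1)c1ccccc1 | intermediate
9 | [4-(benzyloxy)benzylidene]triphenylphosphorane (ylide) | [CH-](c1ccc(OCc2ccccc2)cc1)[P+](c1ccccc1)(c1ccccc1)c1ccccc1 | intermediate (not isolated)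
10 | 1-{2-[4-(benzyloxy)phenyl]ethenyl}-2-[3-(4,4-diethoxybut-1-yn-1-yl)phenoxy]-3,4-dimethoxybenzene, E/Z mixture | COc1ccc(C=Cc2ccc(OCc3ccccc3)cc2)c(Oc2cccc(c2)C#CCC(OCC)OCC)c1OC | intermediate
11 | 4-(2-{2-[3-(4,4-diethoxybutyl)phenoxy]-3,4-dimethoxyphenyl}ethyl)phenol | COc1ccc(CCc2ccc(O)cc2)c(Oc2cccc(CCCC(OCC)OCC)c2)c1OC | intermediate
12 | {4-[2-(2-[3-(4,4-diethoxybutyl)phenoxy]-3,4-dimethoxyphenyl)ethyl]phenoxy}triisopropylsilane | COc1ccc(CCc2ccc(O[Si](C(C)C)(C(C)C)C(C)C)cc2)c(Oc2cccc(CCCC(OCC)OCC)c2)c1OC | intermediate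
13 | 4-[3-(2,3-dimethoxy-6-{2-[4-(triisopropylsilyloxy)phenyl]ethyl}phenoxy)phenyl]butanal | COc1ccc(CCc2ccc(O[Si](C(C)C)(C(C)C)C(C)C)cc2)c(Oc2cccc(CCCC=O)c2)c1OC | intermediate
14 | methyl vinyl ketone (but-3-en-2-one) | CC(=O)C=C | starting material
15 | 2-{2-[3-(2,3-dimethoxy-6-{2-[4-(triisopropylsilyloxy)phenyl]ethyl}phenoxy)phenyl]ethyl}-5-oxohexanal, racemic | COc1ccc(CCc2ccc(O[Si](C(C)C)(C(C)C)C(C)C)cc2)c(Oc2cccc(CCC(C=O)CCC(C)=O)c2)c1OC | intermediate (not isolated)
16 | 4-{2-[3-(2,3-dimethoxy-6-{2-[4-(triisopropylsilyloxy)phenyl]ethyl}phenoxy)phenyl]ethyl}cyclohex-2-en-1-one, racemic | COc1ccc(CCc2ccc(O[Si](C(C)C)(C(C)C)C(C)C)cc2)c(Oc2cccc(CCC3CCC(=O)C=C3)c2)c1OC | intermediate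
17 | 5-{2-[3-(2,3-dimethoxy-6-{2-[4-(triisopropylsilyloxy)phenyl]ethyl}phenoxy)phenyl]ethyl}-7-oxabicyclo[4.1.0]heptan-2-one, racemic diastereomer mixture | COc1ccc(CCc2ccc(O[Si](C(C)C)(C(C)C)C(C)C)cc2)c(Oc2cccc(CCC3CCC(=O)C4OC34)c2)c1OC | intermediate
18 | cesium 4-(2-{3,4-dimethoxy-2-[3-(2-(5-oxo-7-oxabicyclo[4.1.0]heptan-2-yl)ethyl)phenoxy]phenyl}ethyl)phenoxide | [Cs+].COc1ccc(CCc2ccc([O-])cc2)c(Oc2cccc(CCC3CCC(=O)C4OC34)c2)c1OC | intermediate (not isolated)
19 | cesium alkoxide of the macrocyclic 2-aryloxy-3-hydroxycyclohexanone (ring A: C1 ketone, C2 aryloxy, C3 alkoxide, C4 ethano link) | [Cs+].O=C1CCC2C([O-])C1Oc1ccc(cc1)CCc1ccc(OC)c(OC)c1Oc1cccc(c1)CC2 | intermediate (not isolated)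
20 | macrocyclic 2-aryloxycyclohex-2-en-1-one (ring A as enone, ring C dimethyl ether), racemic | O=C1CCC2C=C1Oc1ccc(cc1)CCc1ccc(OC)c(OC)c1Oc1cccc(c1)CC2 | intermediate
21 | macrocyclic 2-aryloxycyclohexa-2,5-dien-1-one (keto tautomer of 22) | O=C1C=CC2C=C1Oc1ccc(cc1)CCc1ccc(OC)c(OC)c1Oc1cccc(c1)CC2 | intermediate (not isolated)
22 | marchantin H ring C dimethyl ether | Oc1ccc2cc1Oc1ccc(cc1)CCc1ccc(OC)c(OC)c1Oc1cccc(c1)CC2 | intermediate
23 | marchantin H | Oc1ccc2cc1Oc1ccc(cc1)CCc1ccc(O)c(O)c1Oc1cccc(c1)CC2 | target

**Summary**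

Total step count: 12. Longest linear sequence: 11 (steps 1, 2 and 4–12).

Steps most likely to fail:

1. Step 10. Intermolecular epoxide opening (oligomerization) may outrun ring closure, the phenoxide may attack the beta carbon, or the beta-alkoxy ketone may fragment by retro-aldol cleavage before it eliminates. The fallback closes the same ether bond by Ullmann coupling on an aromatic ring A and sets out from enone 16. Aromatization under the conditions of step 11 should give the para-alkylphenol F1. Ortho-bromination of this free phenol (NBS, catalytic i-Pr2NH, CH2Cl2, 0 °C) should give the bromophenol F2. Methylation (MeI, K2CO3, acetone) should give the bromoanisole F3, and desilylation (n-Bu4NF, THF) the ring B phenol F4. Intramolecular Ullmann coupling (CuI, N,N-dimethylglycine, Cs2CO3, dioxane, high dilution, 100 °C) should give the macrocyclic trimethyl ether F5. BBr3 as in step 12 then cleaves three methyl ethers and returns to the route at 23.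

2. Step 11. The acidic, oxidizing medium may hydrolyse the aryl enol ether (reopening the macrocycle), oxidize the benzylic methylenes, or stall on a coordinating product. The fallback is a stoichiometric enolate route from 20. Kinetic deprotonation at C6 (LiN(i-Pr)2, THF, −78 °C) and trapping with PhSeCl should give the alpha'-phenylselanyl ketone F6. Oxidation (H2O2, pyridine, CH2Cl2, 0 °C) and selenoxide syn-elimination then give dienone 21, which tautomerizes and rejoins the route at 22.

3. Step 2. Oxidative addition into a bromide flanked by two ortho substituents may be slow, so that reductive debromination or degradation of the aldehyde competes. The fallback replaces copper catalysis by uncatalysed SNAr. Phenol 3 is heated with 2-fluoro-3,4-dimethoxybenzaldehyde (O=Cc1ccc(OC)c(OC)c1F), K2CO3, DMF, 120 °C. The ortho formyl group stabilizes the Meisenheimer intermediate, and the product is 5 itself (no new compound, F0).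

**Further compounds**

F1 | step 10 | 4-{2-[3-(2,3-dimethoxy-6-{2-[4-(triisopropylsilyloxy)phenyl]ethyl}phenoxy)phenyl]ethyl}phenol | COc1ccc(CCc2ccc(O[Si](C(C)C)(C(C)C)C(C)C)cc2)c(Oc2cccc(CCc3ccc(O)cc3)c2)c1OC
F2 | step 10 | 2-bromo-4-{2-[3-(2,3-dimethoxy-6-{2-[4-(triisopropylsilyloxy)phenyl]ethyl}phenoxy)phenyl]ethyl}phenol | COc1ccc(CCc2ccc(O[Si](C(C)C)(C(C)C)C(C)C)cc2)c(Oc2cccc(CCc3ccc(O)c(Br)c3)c2)c1OC
F3 | step 10 | {4-[2-(2-{3-[2-(3-bromo-4-methoxyphenyl)ethyl]phenoxy}-3,4-dimethoxyphenyl)ethyl]phenoxy}triisopropylsilane | COc1ccc(CCc2ccc(O[Si](C(C)C)(C(C)C)C(C)C)cc2)c(Oc2cccc(CCc3ccc(OC)c(Br)c3)c2)c1OC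
F4 | step 10 | 4-[2-(2-{3-[2-(3-bromo-4-methoxyphenyl)ethyl]phenoxy}-3,4-dimethoxyphenyl)ethyl]phenol | COc1ccc(CCc2ccc(O)cc2)c(Oc2cccc(CCc3ccc(OC)c(Br)c3)c2)c1OC
F5 | step 10 | marchantin H trimethyl ether | COc1ccc2cc1Oc1ccc(cc1)CCc1ccc(OC)c(OC)c1Oc1cccc(c1)CC2
F6 | step 11 | macrocyclic 2-aryloxy-6-(phenylselanyl)cyclohex-2-en-1-one | O=C1C([Se]c3ccccc3)CC2C=C1Oc1ccc(cc1)CCc1ccc(OC)c(OC)c1Oc1cccc(c1)CC2
F0 | step 2 | none | none
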